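## Analysis of the target

Compound 18 is a chamigrane-type spirocycle in which two cyclohexane rings share one quaternary carbon. Numbering used below: ring A is C1 (CMe2), C2 (CHBr), C3, C4, C5 (C=CH2) and the spiro carbon C6, and ring B is C6, C7, C8 (CHBr), C9 (C(CH3)OH), C10 and C11. There are four stereocentres: the quaternary C6, the vicinal pair C8/C9 and the isolated C2. In ring B the C9 oxygen is trans to the C8 bromine and cis-1,4 to C5, and C2–Br lies on the C7 side of ring A. C6 is stereogenic only because its two ring B methylenes C7 and C11 differ at their neighbours C8 and C10, so nothing near C6 tells a reagent at C2 which side is which, and C2 cannot be set by substrate control. The sensitive groups are the trans-bromohydrin (epoxide with base), the C2 bromide next to CMe2 (not accessible by SN2, prone to Wagner–Meerwein shifts on ionization), the exocyclic alkene (acid), and the crowded C1–C6–C5 array. The strategy rests on ring B: O–C9 cis to C5 and anti to Br–C8 is the geometry of a 2-oxabicyclo[2.2.2]octan-3-one with C5 as lactone carbonyl, C6 and C9 as bridgeheads and C8 as the brominated bridge carbon.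

## Retrosynthetic reasoning

**18 ⇒ 16 (via 17), cut C3–C4.** Ring A is opened between the two CH2 groups. C4 and the exocyclic CH2 become the two ends of a 2-substituted allylsilane on C5, and C3 becomes a primary carbon with a leaving group next to the C2 bromide. This closure gives the methylene directly, so no hindered C5 ketone has to be methylenated and no base comes near the bromohydrin or the C2 bromide. The forward reaction must alkylate the allylsilane terminus at C3 without touching C2. A ring A built first as a 1,3-dione was set aside, because it needs a ketone-to-CMe2 exchange beside a bromide and leaves C2 without control.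

**16 ⇒ 14 (via 15), two C–C bonds at C5.** The allylsilane is traced to the lactone carbonyl of 14 by double addition of a silylmethyl organometallic and Peterson elimination. This is the point where the temporary bridge is removed: the C9 hydroxyl is set free and C5 receives both of its carbon neighbours. Until then the lactone protects the C5 carbonyl and the tertiary alcohol at once and holds ring B so that no epoxide can form.

**14 ⇒ 12 (via 13), the C2–Br bond.** The bromide is introduced on C2 as the α-carbon of aldehyde 12. An enamine catalyst decides the configuration, which is needed because the substrate cannot. Electrophilic bromination also avoids any substitution at a neopentyl carbon. Reduction in the same flask secures the centre as the bromohydrin.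

**12 ⇒ 8 + 9 (via 10 and 11), the C1–C2 bond.** C1 must carry two methyls and C2 while bonded to quaternary C6. A tertiary radical at C1, made from the isopropenyl group of 8 by hydrogen-atom transfer and trapped by acrolein 9, forms this bond without a cation that could trigger an acyl shift from C6. The third carbon of 9 is then removed through the silyl enol ether 11.

**8 ⇒ 5 (via 6 and 7), functional group changes at C1.** The free carboxyl of 5 is turned into a methyl ketone and then into the isopropenyl group. Both operations leave the lactone and the ring bromide alone.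

**5 ⇒ 4, the C9–O and C8–Br bonds.** The lactone ring and three stereocentres are traced to the achiral diacid 4. Bromine adds to one face of the alkene and the carboxyl on the other face closes on the methyl-bearing carbon. Because a carboxyl can only reach across the ring from its own side, choosing the alkene face and choosing the carboxyl are one decision. The two carboxyl carbons leave the step already differentiated, as lactone (future C5) and acid (future C1).

**4 ⇒ 1 + 2 (via 3), the second carboxyl.** The diacid comes from the commercial monoacid 1 by carboxylation of its dianion 3 with carbon dioxide 2.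

## Alternatives that were turned down

Alternative 1: The disconnection cuts both bonds from C6 to the ring B methylenes C7 and C11. In the forward sense cyclohexane-1,3-dione A2 adds twice to penta-1,4-dien-3-one A3 and gives the achiral spiro[5.5]undecane-1,5,9-trione A1.
- For it: the whole spiro skeleton arises in one step from two simple compounds, with carbonyls at C1, C5 and C9 where functionality is needed. On skeletal step economy it is clearly stronger than the chosen route.
- Against it: A1 has no stereocentre. C6 becomes stereogenic only after C1 is told from C5 and C8 from C10, two independent desymmetrizations whose senses must match. C9 and C2 need further selective events. The C1 carbonyl must still become CMe2 next to the spiro carbon with bromine on C2, in a 1,3-dione that is prone to retro-Claisen cleavage.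
- Comparison: the chosen route builds ring A over several steps, but one event gives C6, C8 and C9 and differentiates the two carbonyl carbons on C6.

Alternative 2: The disconnection cuts C6–C7 by a retro-Claisen step. In the forward sense the allyl vinyl ether 6-bromo-2-ethenyl-2,5,5-trimethyl-3,4,5,6,7,8-hexahydro-2H-chromene A5, drawn from (R)-linalool A6, rearranges thermally to 2-bromo-1,1,9-trimethylspiro[5.5]undec-8-en-5-one A4.
- For it: the CMe2–CHBr unit can come from a terpene-type bromonium cyclization, the natural way to make a neopentyl bromide. Chirality passes from the carbinol carbon to C6 through a cyclic transition state. On this point and on length it is stronger than the chosen route.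
- Against it: in A5 the bromine-bearing carbon and the carbinol carbon are far apart, so A5 forms as a diastereomer pair unless the bromocyclization is itself enantioselective. The shift inside the ring must go through a boat. Afterwards ring B of A4 has only an alkene, so the C8/C9 bromohydrin depends on a face bias from C5=O against CMe2, and the hindered C5 ketone must be methylenated last beside a base-sensitive bromohydrin.
- Comparison: the chosen route takes the ring B triad and its relation to C6 from the geometry of a bridged lactone instead of a facial bias, and it forms the methylene without a ketone methylenation.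

Alternative 3: The disconnection cuts C5–C6. In the forward sense Ph3PAuNTf2 activates the alkyne of 4-[(3S)-3-bromo-2-methylhept-6-yn-2-yl]phenol A8 so that the para carbon attacks, giving 2-bromo-1,1-dimethyl-5-methylidenespiro[5.5]undeca-7,10-dien-9-one A7.
- For it: ring A, the exocyclic methylene and the spiro junction form in one step, and C2 is carried from an acyclic precursor. For the methylene this is as direct as the chosen closure, and it is more convergent.
- Against it: in A7 the spiro carbon is not a stereocentre because its two enone arms are identical. The arms must then be told apart under the influence of the remote C2 or of a catalyst. Ring B must gain a methyl at the carbonyl carbon, lose one alkene and add HBr across the other in a defined sense, passing through bis-allylic tertiary alcohols that rearomatize easily. The ipso attack also creates a quaternary carbon next to CMe2.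
- Comparison: this route postpones C6, C8 and C9 to the end, whereas the chosen route sets them first and together.

Key step: step 2

Assumption: the sense of induction of the pyrrolidine catalyst is taken from its usual model; should it give the antipodal sense, (2R,5R)-2,5-diphenylpyrrolidine replaces its enantiomer in step 7. The cinchona catalyst in step 2 is chosen so that (1R,4S,6R)-5 is formed.

## Route

Step 1
Reactants: 1 4-methylcyclohex-3-ene-1-carboxylic acid (racemic); 2 carbon dioxide
Product: 4 4-methylcyclohex-3-ene-1,1-dicarboxylic acid, via dilithium enediolate 3 (not isolated)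
Conditions: LiN(i-Pr)2 (2.2 equiv), THF, 0 → 50 °C; then CO2, −78 °C; cold 2 M HCl
Reagents that add atoms: none
Why: Double deprotonation gives the enediolate dianion, which is C-carboxylated by carbon dioxide (dianion carboxylation to a malonic acid); the stereocentre of racemic 1 is erased and 4 is achiral, and a cold work-up avoids malonic decarboxylation.

Step 2
Reactants: 4 4-methylcyclohex-3-ene-1,1-dicarboxylic acid
Product: 5 (1R,4S,6R)-6-bromo-1-methyl-3-oxo-2-oxabicyclo[2.2.2]octane-4-carboxylic acid
Conditions: NBS (1.1 equiv), (DHQD)2PHAL or (DHQ)2PHAL (hydroquinidine or hydroquinine 1,4-phthalazinediyl diether, 10 mol%, the pseudoenantiomer that delivers 5), CHCl3/toluene, −40 °C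
Reagents that add atoms: N-bromosuccinimide, O=C1CCC(=O)N1Br
Why: Proposed new method: the protonated cinchona catalyst binds the diacid as an ion pair and NBS transfers Br+ to one enantiotopic face of the ring alkene, after which the carboxyl on the opposite face opens the bromonium ion anti at the methyl-bearing carbon; the closest known reaction type is the bis-cinchona-catalysed bromolactonization of cyclohexene- and cyclohexadiene-carboxylic acids, not yet shown for a geminal diacid closing to a bridged δ-lactone. The one ring that closes is the δ-lactone, formed by 6-exo attack (counted through the CH2–CH2 arm) of carboxylate oxygen on the tertiary carbon while the cyclohexene passes through a boat. C6 (C–Br) is set by the alkene face that the catalyst selects, and C1 (C–O) follows from anti opening of the bromonium ion. C4 is fixed because only the carboxyl on the face opposite to bromine can reach across the ring, so the choice of face and the choice of carboxyl are one decision. The step needs enantiofacial selectivity, which only the catalyst can supply since 4 is achiral, and δ- over γ-lactone regioselectivity, which the methyl group supplies by making its carbon the Markovnikov terminus of the bromonium ion. The remaining acid sits at a bridgehead, where the enol needed for decarboxylation would violate Bredt's rule.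

Step 3
Reactants: 5 (1R,4S,6R)-6-bromo-1-methyl-3-oxo-2-oxabicyclo[2.2.2]octane-4-carboxylic acid
Product: 7 (1R,4S,6R)-4-acetyl-6-bromo-1-methyl-2-oxabicyclo[2.2.2]octan-3-one, via acid chloride 6 (not isolated)
Conditions: (COCl)2, DMF (cat.), CH2Cl2, 0 °C → rt; then Me2CuLi (1.3 equiv), Et2O, −78 °C
Reagents that add atoms: lithium dimethylcuprate, [Li+].C[Cu-]C (methyl group); oxalyl chloride, ClC(=O)C(=O)Cl (chlorine of intermediate 6 only)
Why: Acyl chloride formation followed by Gilman cuprate acylation stops cleanly at the ketone; at −78 °C the hindered lactone and the secondary bromide are not attacked, and no stereocentre is touched.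

Step 4
Reactants: 7 (1R,4S,6R)-4-acetyl-6-bromo-1-methyl-2-oxabicyclo[2.2.2]octan-3-one
Product: 8 (1R,4S,6R)-6-bromo-1-methyl-4-(prop-1-en-2-yl)-2-oxabicyclo[2.2.2]octan-3-one
Conditions: Zn, CH2Br2, TiCl4, THF/CH2Cl2, 0 °C → rt
Reagents that add atoms: dibromomethane, BrCBr
Why: Takai–Lombardo methylenation: the methylene reagent formed from Zn, CH2Br2 and TiCl4 converts ketones but not lactones, and being non-basic it does not cleave the β-keto lactone or enolize the methyl ketone.

Step 5
Reactants: 8 (1R,4S,6R)-6-bromo-1-methyl-4-(prop-1-en-2-yl)-2-oxabicyclo[2.2.2]octan-3-one; 9 acrolein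
Product: 10 4-[(1R,4S,6R)-6-bromo-1-methyl-3-oxo-2-oxabicyclo[2.2.2]octan-4-yl]-4-methylpentanal
Conditions: Fe(acac)3 (30 mol%), PhSiH3, acrolein (3 equiv), EtOH/(CH2OH)2, 60 °C
Reagents that add atoms: none
Why: Metal-hydride hydrogen-atom transfer to the terminal CH2 gives the tertiary radical at the future C1, which adds to acrolein (Giese-type reductive olefin coupling) to make the quaternary gem-dimethyl carbon beside the bridgehead. A radical is used because a cation at this carbon would invite an acyl shift from the bridgehead, and 1,2-shift of the lactone carbonyl in the radical is slow compared with trapping.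

Step 6
Reactants: 10 4-[(1R,4S,6R)-6-bromo-1-methyl-3-oxo-2-oxabicyclo[2.2.2]octan-4-yl]-4-methylpentanal
Product: 12 3-[(1R,4S,6R)-6-bromo-1-methyl-3-oxo-2-oxabicyclo[2.2.2]octan-4-yl]-3-methylbutanal, via trimethylsilyl enol ether 11 (not isolated)
Conditions: Me3SiOTf, Et3N, CH2Cl2, 0 °C; filter; then O3, CH2Cl2, −78 °C; Me2S
Reagents that add atoms: ozone, [O-][O+]=O (oxygen of the new aldehyde); trimethylsilyl trifluoromethanesulfonate, C[Si](C)(C)OS(=O)(=O)C(F)(F)F (silyl group of intermediate 11 only)
Why: One-carbon degradation of an aldehyde by ozonolysis of its silyl enol ether; the lactone carbonyl has no α-hydrogen and cannot be silylated, and the electron-rich enol ether is the only alkene present.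

Step 7
Reactants: 12 3-[(1R,4S,6R)-6-bromo-1-methyl-3-oxo-2-oxabicyclo[2.2.2]octan-4-yl]-3-methylbutanal
Product: 14 (1R,4S,6R)-6-bromo-4-[(3R)-3-bromo-4-hydroxy-2-methylbutan-2-yl]-1-methyl-2-oxabicyclo[2.2.2]octan-3-one, via (2R)-2-bromo aldehyde 13 (not isolated)
Conditions: (2S,5S)-2,5-diphenylpyrrolidine (20 mol%), 4,4-dibromo-2,6-di-tert-butylcyclohexa-2,5-dien-1-one, PhCO2H, H2O, CH2Cl2/pentane, −40 °C; then NaBH4, MeOH, −40 → 0 °C
Reagents that add atoms: 4,4-dibromo-2,6-di-tert-butylcyclohexa-2,5-dien-1-one, CC(C)(C)C1=CC(Br)(Br)C=C(C(C)(C)C)C1=O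
Why: Organocatalytic enamine α-bromination of an aldehyde: the E-enamine is brominated on the face away from the phenyl group that flanks it, so the catalyst alone sets the future C2, where the substrate has no bias and SN2 is not available. Reduction in the same flask prevents racemization of the α-bromo aldehyde, and NaBH4 leaves the hindered lactone intact.

Step 8
Reactants: 14 (1R,4S,6R)-6-bromo-4-[(3R)-3-bromo-4-hydroxy-2-methylbutan-2-yl]-1-methyl-2-oxabicyclo[2.2.2]octan-3-one
Product: 16 (1R,2R,4R)-2-bromo-4-[(3R)-3-bromo-4-hydroxy-2-methylbutan-2-yl]-1-methyl-4-[3-(trimethylsilyl)prop-1-en-2-yl]cyclohexan-1-ol, via bis(silylmethyl) carbinol 15 (not isolated)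
Conditions: Me3SiCH2MgCl (6 equiv), CeCl3 (6 equiv), THF, −78 °C → rt; aq. NH4Cl; then SiO2, CH2Cl2, rt
Reagents that add atoms: (trimethylsilyl)methylmagnesium chloride, C[Si](C)(C)C[Mg]Cl
Why: Double addition of the silylmethyl reagent made from Me3SiCH2MgCl and CeCl3 to the lactone gives a tertiary β-hydroxysilane, and acid-promoted Peterson elimination gives the 2-substituted allylsilane while freeing the C9 hydroxyl. Epoxide closure of the ring B alkoxide is disfavoured because the required diaxial conformer would put the tert-alkyl group axial; no stereocentre changes.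

Step 9
Reactants: 16 (1R,2R,4R)-2-bromo-4-[(3R)-3-bromo-4-hydroxy-2-methylbutan-2-yl]-1-methyl-4-[3-(trimethylsilyl)prop-1-en-2-yl]cyclohexan-1-ol
Product: 18 (2S,6R,8R,9R)-2,8-dibromo-1,1,9-trimethyl-5-methylidenespiro[5.5]undecan-9-ol, via primary triflate 17 (not isolated)
Conditions: Tf2O (1.05 equiv), 2,6-di-tert-butyl-4-methylpyridine, CH2Cl2, −78 °C; then (CF3)2CHOH, −78 → 0 °C; aq. NaHCO3
Reagents that add atoms: trifluoromethanesulfonic anhydride, O=S(=O)(OS(=O)(=O)C(F)(F)F)C(F)(F)F (triflyl group of intermediate 17 only)
Why: Proposed new method: selective triflation of the primary hydroxyl gives a β-bromoalkyl triflate whose ionization is assisted by the neighbouring bromine, and the terminal carbon of the allylsilane attacks the primary carbon through a six-membered transition state with loss of silicon (SE2'), which closes ring A and leaves the exocyclic methylene; the closest known reaction type is the bromonium-initiated cation–olefin cyclization terminated by an allylsilane, together with the solvolytic generation of bromonium ions from β-bromoalkyl sulfonates and halides. Attack occurs at the CH2 carbon, so the C2–Br centre made in step 7 is carried over unchanged, and the hindered pyridine and the fluorinated alcohol take up the acid and the silyl triflate that would otherwise protodesilylate the allylsilane.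

## Compound list

1 | 4-methylcyclohex-3-ene-1-carboxylic acid (racemic) | CC1=CCC(CC1)C(=O)O | starting material
2 | carbon dioxide | O=C=O | starting material
3 | dilithium enediolate (dianion) of 1 | CC1=CCC(CC1)=C([O-])[O-].[Li+].[Li+] | intermediate
4 | 4-methylcyclohex-3-ene-1,1-dicarboxylic acid | CC1=CCC(CC1)(C(=O)O)C(=O)O | intermediate
5 | (1R,4S,6R)-6-bromo-1-methyl-3-oxo-2-oxabicyclo[2.2.2]octane-4-carboxylic acid | OC(=O)[C@@]12CC[C@@](C)(OC1=O)[C@H](Br)C2 | intermediate
6 | (1R,4R,6R)-6-bromo-1-methyl-3-oxo-2-oxabicyclo[2.2.2]octane-4-carbonyl chloride | ClC(=O)[C@@]12CC[C@@](C)(OC1=O)[C@H](Br)C2 | intermediate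
7 | (1R,4S,6R)-4-acetyl-6-bromo-1-methyl-2-oxabicyclo[2.2.2]octan-3-one | CC(=O)[C@@]12CC[C@@](C)(OC1=O)[C@H](Br)C2 | intermediate
8 | (1R,4S,6R)-6-bromo-1-methyl-4-(prop-1-en-2-yl)-2-oxabicyclo[2.2.2]octan-3-one | CC(=C)[C@@]12CC[C@@](C)(OC1=O)[C@H](Br)C2 | intermediate
9 | acrolein (prop-2-enal) | C=CC=O | starting material
10 | 4-[(1R,4S,6R)-6-bromo-1-methyl-3-oxo-2-oxabicyclo[2.2.2]octan-4-yl]-4-methylpentanal | O=CCCC(C)(C)[C@@]12CC[C@@](C)(OC1=O)[C@H](Br)C2 | intermediate
11 | (1R,4S,6R)-6-bromo-1-methyl-4-[2-methyl-5-(trimethylsilyloxy)pent-4-en-2-yl]-2-oxabicyclo[2.2.2]octan-3-one (E/Z mixture, Z drawn) | C[Si](C)(C)O/C=C\CC(C)(C)[C@@]12CC[C@@](C)(OC1=O)[C@H](Br)C2 | intermediate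
12 | 3-[(1R,4S,6R)-6-bromo-1-methyl-3-oxo-2-oxabicyclo[2.2.2]octan-4-yl]-3-methylbutanal | O=CCC(C)(C)[C@@]12CC[C@@](C)(OC1=O)[C@H](Br)C2 | intermediate
13 | (2R)-2-bromo-3-[(1R,4S,6R)-6-bromo-1-methyl-3-oxo-2-oxabicyclo[2.2.2]octan-4-yl]-3-methylbutanal | O=C[C@H](Br)C(C)(C)[C@@]12CC[C@@](C)(OC1=O)[C@H](Br)C2 | intermediate
14 | (1R,4S,6R)-6-bromo-4-[(3R)-3-bromo-4-hydroxy-2-methylbutan-2-yl]-1-methyl-2-oxabicyclo[2.2.2]octan-3-one | OC[C@H](Br)C(C)(C)[C@@]12CC[C@@](C)(OC1=O)[C@H](Br)C2 | intermediate
15 | (1R,2R,4S)-2-bromo-4-[(3R)-3-bromo-4-hydroxy-2-methylbutan-2-yl]-4-[2-hydroxy-1,3-bis(trimethylsilyl)propan-2-yl]-1-methylcyclohexan-1-ol | C[Si](C)(C)CC(O)(C[Si](C)(C)C)[C@]1(CC[C@@](C)(O)[C@H](Br)C1)C(C)(C)[C@@H](Br)CO | intermediate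
16 | (1R,2R,4R)-2-bromo-4-[(3R)-3-bromo-4-hydroxy-2-methylbutan-2-yl]-1-methyl-4-[3-(trimethylsilyl)prop-1-en-2-yl]cyclohexan-1-ol | C=C(C[Si](C)(C)C)[C@]1(CC[C@@](C)(O)[C@H](Br)C1)C(C)(C)[C@@H](Br)CO | intermediate
17 | primary trifluoromethanesulfonate of 16 (triflate on the CH2OH oxygen, all centres as in 16) | C=C(C[Si](C)(C)C)[C@]1(CC[C@@](C)(O)[C@H](Br)C1)C(C)(C)[C@@H](Br)COS(=O)(=O)C(F)(F)F | intermediate
18 | (2S,6R,8R,9R)-2,8-dibromo-1,1,9-trimethyl-5-methylidenespiro[5.5]undecan-9-ol | C=C1CC[C@H](Br)C(C)(C)[C@@]12CC[C@@](C)(O)[C@H](Br)C2 | target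

## Step count and least certain steps

Total: 9 steps. Longest linear sequence: 9 steps (the route is linear from 1).

**Step 2 (key step).** The likeliest failures are weak discrimination between the two alkene faces, because the diacid can pair with the catalyst through either carboxyl and the uncatalysed bromolactonization of a dicarboxylate is fast, and closure at the less substituted alkene carbon to the five-membered lactone. Fallback: setting out from 4, NBS and NaHCO3 in aqueous acetonitrile give the racemic bromolactone acid, that is 5 together with its enantiomer (1S,4R,6S)-6-bromo-1-methyl-3-oxo-2-oxabicyclo[2.2.2]octane-4-carboxylic acid F1. Crystallization with 1-phenylethylamine, of the handedness that gives the less soluble salt with 5, separates the 1-phenylethylammonium salt of 5 F2, and acidification returns to 5.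

**Step 9.** The likeliest failures are ionization toward the secondary neopentyl carbon with migration of a C1 methyl group, protodesilylation of the allylsilane by traces of triflic acid, and alkylation too slow to compete with decomposition of the triflate. Fallback: setting out from 14, tosyl chloride in pyridine gives the primary tosylate [(2R)-2-bromo-3-[(1R,4S,6R)-6-bromo-1-methyl-3-oxo-2-oxabicyclo[2.2.2]octan-4-yl]-3-methylbutyl] 4-methylbenzenesulfonate F3. MeLi at −78 °C opens the lactone to the methyl ketone (2R)-3-[(1S,3R,4R)-1-acetyl-3-bromo-4-hydroxy-4-methylcyclohexyl]-2-bromo-3-methylbutyl 4-methylbenzenesulfonate F4, which may rest as its bridged hemiketal. LiN(SiMe3)2 at −78 → 0 °C closes ring A by intramolecular enolate alkylation to (2S,6S,8R,9R)-2,8-dibromo-9-hydroxy-1,1,9-trimethylspiro[5.5]undecan-5-one F5. Non-basic methylenation with Cp2Ti(μ-Cl)(μ-CH2)AlMe2 then gives 18.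

**Step 5.** The likeliest failure is that the very crowded tertiary radical is reduced (net hydrogenation of the alkene) before it adds to acrolein; oligomerization of acrolein under the reducing conditions is a second risk. Fallback: setting out from 8, HCl adds in the Markovnikov sense to give (1R,4R,6R)-6-bromo-4-(2-chloropropan-2-yl)-1-methyl-2-oxabicyclo[2.2.2]octan-3-one F6. TiCl4-promoted coupling with allyltrimethylsilane gives (1R,4S,6R)-6-bromo-1-methyl-4-(2-methylpent-4-en-2-yl)-2-oxabicyclo[2.2.2]octan-3-one F7, and ozonolysis of the terminal alkene returns to 12, so that steps 5 and 6 are both replaced. This path passes through the tertiary cation that the radical route avoids, so allyl transfer has to outrun any acyl shift from the bridgehead.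

**Step 7.** The likeliest failures are slow enamine formation at the hindered aldehyde, which lets uncatalysed bromination erode the selectivity, and racemization of the α-bromo aldehyde before it is reduced. Fallback: setting out from 12, NaClO2 oxidation gives 3-[(1R,4S,6R)-6-bromo-1-methyl-3-oxo-2-oxabicyclo[2.2.2]octan-4-yl]-3-methylbutanoic acid F8. Its mixed pivalic anhydride acylates lithiated (4R)-4-benzyl-1,3-oxazolidin-2-one to give the imide (4R)-4-benzyl-3-{3-[(1R,4S,6R)-6-bromo-1-methyl-3-oxo-2-oxabicyclo[2.2.2]octan-4-yl]-3-methylbutanoyl}-1,3-oxazolidin-2-one F9. The dibutylboron enolate (Bu2BOTf, i-Pr2NEt) is brominated by NBS on the face away from the benzyl group to give the (2R)-bromo imide (4R)-4-benzyl-3-{(2R)-2-bromo-3-[(1R,4S,6R)-6-bromo-1-methyl-3-oxo-2-oxabicyclo[2.2.2]octan-4-yl]-3-methylbutanoyl}-1,3-oxazolidin-2-one F10. NaBH4 in wet THF removes the auxiliary reductively and returns to 14.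

**Step 8.** The likeliest failure is that addition stalls after the first silylmethyl group, because the resulting ketone is shielded by two adjacent quaternary carbons, followed by loss of silicon on work-up. Slow epoxide closure of either bromo alkoxide, in ring B or in the side chain, during a long reaction is a second risk. Fallback: setting out from 14, Me3SiCH2Li at −78 °C, after deprotonation of the hydroxyl, is stopped at the mono-adduct 1-[(1S,3R,4R)-3-bromo-1-[(3R)-3-bromo-4-hydroxy-2-methylbutan-2-yl]-4-hydroxy-4-methylcyclohexyl]-2-(trimethylsilyl)ethan-1-one F11. The small, non-basic titanium methylidene from Cp2Ti(μ-Cl)(μ-CH2)AlMe2 converts this α-silyl ketone into the allylsilane and returns to 16.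

## Further compounds

F1 | step 2 | (1S,4R,6S)-6-bromo-1-methyl-3-oxo-2-oxabicyclo[2.2.2]octane-4-carboxylic acid | OC(=O)[C@]12CC[C@](C)(OC1=O)[C@@H](Br)C2
F2 | step 2 | 1-phenylethylammonium (1R,4S,6R)-6-bromo-1-methyl-3-oxo-2-oxabicyclo[2.2.2]octane-4-carboxylate (the structure does not show the hand of the amine) | CC([NH3+])c1ccccc1.[O-]C(=O)[C@@]12CC[C@@](C)(OC1=O)[C@H](Br)C2
F3 | step 9 | [(2R)-2-bromo-3-[(1R,4S,6R)-6-bromo-1-methyl-3-oxo-2-oxabicyclo[2.2.2]octan-4-yl]-3-methylbutyl] 4-methylbenzenesulfonate | Cc1ccc(cc1)S(=O)(=O)OC[C@H](Br)C(C)(C)[C@@]12CC[C@@](C)(OC1=O)[C@H](Br)C2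
F4 | step 9 | (2R)-3-[(1S,3R,4R)-1-acetyl-3-bromo-4-hydroxy-4-methylcyclohexyl]-2-bromo-3-methylbutyl 4-methylbenzenesulfonate | CC(=O)[C@]1(CC[C@@](C)(O)[C@H](Br)C1)C(C)(C)[C@@H](Br)COS(=O)(=O)c1ccc(C)cc1
F5 | step 9 | (2S,6S,8R,9R)-2,8-dibromo-9-hydroxy-1,1,9-trimethylspiro[5.5]undecan-5-one | O=C1CC[C@H](Br)C(C)(C)[C@@]12CC[C@@](C)(O)[C@H](Br)C2
F6 | step 5 | (1R,4R,6R)-6-bromo-4-(2-chloropropan-2-yl)-1-methyl-2-oxabicyclo[2.2.2]octan-3-one | CC(C)(Cl)[C@@]12CC[C@@](C)(OC1=O)[C@H](Br)C2
F7 | step 5 | (1R,4S,6R)-6-bromo-1-methyl-4-(2-methylpent-4-en-2-yl)-2-oxabicyclo[2.2.2]octan-3-one | C=CCC(C)(C)[C@@]12CC[C@@](C)(OC1=O)[C@H](Br)C2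
F8 | step 7 | 3-[(1R,4S,6R)-6-bromo-1-methyl-3-oxo-2-oxabicyclo[2.2.2]octan-4-yl]-3-methylbutanoic acid | OC(=O)CC(C)(C)[C@@]12CC[C@@](C)(OC1=O)[C@H](Br)C2
F9 | step 7 | (4R)-4-benzyl-3-{3-[(1R,4S,6R)-6-bromo-1-methyl-3-oxo-2-oxabicyclo[2.2.2]octan-4-yl]-3-methylbutanoyl}-1,3-oxazolidin-2-one | O=C(CC(C)(C)[C@@]12CC[C@@](C)(OC1=O)[C@H](Br)C2)N1[C@H](Cc2ccccc2)COC1=O
F10 | step 7 | (4R)-4-benzyl-3-{(2R)-2-bromo-3-[(1R,4S,6R)-6-bromo-1-methyl-3-oxo-2-oxabicyclo[2.2.2]octan-4-yl]-3-methylbutanoyl}-1,3-oxazolidin-2-one | O=C([C@H](Br)C(C)(C)[C@@]12CC[C@@](C)(OC1=O)[C@H](Br)C2)N1[C@H](Cc2ccccc2)COC1=O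
F11 | step 8 | 1-[(1S,3R,4R)-3-bromo-1-[(3R)-3-bromo-4-hydroxy-2-methylbutan-2-yl]-4-hydroxy-4-methylcyclohexyl]-2-(trimethylsilyl)ethan-1-one | C[Si](C)(C)CC(=O)[C@]1(CC[C@@](C)(O)[C@H](Br)C1)C(C)(C)[C@@H](Br)CO
A1 | alternative 1 | spiro[5.5]undecane-1,5,9-trione | O=C1CCC2(CC1)C(=O)CCCC2=O
A2 | alternative 1 | cyclohexane-1,3-dione | O=C1CCCC(=O)C1
A3 | alternative 1 | penta-1,4-dien-3-one | C=CC(=O)C=C
A4 | alternative 2 | 2-bromo-1,1,9-trimethylspiro[5.5]undec-8-en-5-one (configuration as in the SMILES) | O=C1CC[C@H](Br)C(C)(C)[C@@]12CCC(C)=CC2
A5 | alternative 2 | 6-bromo-2-ethenyl-2,5,5-trimethyl-3,4,5,6,7,8-hexahydro-2H-chromene (configuration as in the SMILES) | C=C[C@@]1(C)CCC2=C(O1)CC[C@H](Br)C2(C)C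
A6 | alternative 2 | (R)-linalool | C=C[C@](C)(O)CCC=C(C)C
A7 | alternative 3 | 2-bromo-1,1-dimethyl-5-methylidenespiro[5.5]undeca-7,10-dien-9-one (configuration as in the SMILES) | C=C1CC[C@H](Br)C(C)(C)C12C=CC(=O)C=C2
A8 | alternative 3 | 4-[(3S)-3-bromo-2-methylhept-6-yn-2-yl]phenol | C#CCC[C@H](Br)C(C)(C)c1ccc(O)cc1
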